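**Plan**

- Retrosynthesis removes the eight C–Br bonds and the O-alkyl groups first. The central ring B has its hydroxyl carbons C1/C4 para, its aryloxy carbons at C2/C5 and its brominated carbons at C3/C6. It is then cut at three C–C bonds: C4–C3, C2–C1 and C1–C6.
- This makes C4 a methoxycarbene carbon on chromium, C1 a CO ligand, C3–C2 an aryl ethynyl ether and C6–C5 a 1-aryloxyvinyl group.
- Forward, 4-isopropoxyphenol supplies the outer rings A and C ready-made. One portion becomes the vinyl ether and then the chromium carbene complex, the other becomes the terminal ynol ether.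
- Carbene complex, alkyne and one CO close ring B, the only ring formed, in a Dötz benzannulation. O-methylation, removal of the isopropyl groups, eightfold bromination and demethylation finish the route.
- The target has no stereocentre and no stereogenic double bond, so only regiochemistry has to be set. The orientation of alkyne insertion fixes the oxygen pattern of ring B, and the dominance of free OH over ether oxygen fixes the bromine pattern of rings A and C.

Key step: step 5

Remark: 4-isopropoxyphenol, vinyl acetate, trichloroethylene and Cr(CO)6 are taken as purchased; isopropyl ethers are used on the outer rings so they can be removed while ring B stays masked as its dimethyl ether during bromination; in the SMILES, CO ligands are written as Cr=C=O and the hexahapto bond of 14 as a dot.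

**Route**

Step 1
Reactants: 1 4-isopropoxyphenol; 2 vinyl acetate
Product: 3 1-isopropoxy-4-(vinyloxy)benzene
Conditions: vinyl acetate (2 equiv), [Ir(cod)Cl]2 (1 mol%), Na2CO3 (0.6 equiv), toluene, 100 °C
Reagents that add atoms: vinyl acetate (compound 2), CC(=O)OC=C
Why: Iridium-catalysed transvinylation of a phenol with vinyl acetate is an established entry to aryl vinyl ethers and is well suited to 4-alkoxyphenols.

Step 2
Reactants: 3 1-isopropoxy-4-(vinyloxy)benzene; 4 chromium hexacarbonyl
Product: 7 pentacarbonyl[methoxy(1-(4-isopropoxyphenoxy)vinyl)carbene]chromium, via vinyllithium 5 (not isolated), via lithium acylchromate 6 (not isolated)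
Conditions: t-BuLi (1.1 equiv), THF, −78 °C; Cr(CO)6, THF, −78 → 0 °C; Me3OBF4, CH2Cl2, 0 °C
Reagents that add atoms: chromium hexacarbonyl (compound 4), O=C=[Cr](=C=O)(=C=O)(=C=O)(=C=O)=C=O; trimethyloxonium tetrafluoroborate, C[O+](C)C.F[B-](F)(F)F
Why: α-Lithiation of the enol ether at the vinylic carbon next to oxygen, followed by the Fischer carbene synthesis (organolithium addition to a CO ligand of Cr(CO)6, then O-methylation of the acylmetalate with a Meerwein salt), is the standard route to alkenyl(methoxy)carbene complexes.

Step 3
Reactants: 1 4-isopropoxyphenol; 8 trichloroethylene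
Product: 10 (E)-1-[(1,2-dichlorovinyl)oxy]-4-isopropoxybenzene, via dichloroethyne 9 (not isolated)
Conditions: ClCH=CCl2 (1.5 equiv), K2CO3, DMF, 70 °C
Reagents that add atoms: trichloroethylene (compound 8), ClC=C(Cl)Cl
Why: Base eliminates HCl from trichloroethylene and the phenoxide adds anti across the resulting dichloroethyne, the known first stage of the dichlorovinyl ether route to ynol ethers, which should give the E isomer.

Step 4
Reactants: 10 (E)-1-[(1,2-dichlorovinyl)oxy]-4-isopropoxybenzene
Product: 13 1-(ethynyloxy)-4-isopropoxybenzene, via chloroalkyne 11 (not isolated), via lithium acetylide 12 (not isolated)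
Conditions: n-BuLi (2.3 equiv), THF, −78 → −40 °C; H2O, −78 → 0 °C
Reagents that add atoms: none
Why: Dehydrochlorination by the first equivalent of n-BuLi and chlorine–lithium exchange by the second give the lithium aryloxyacetylide (second stage of the dichlorovinyl ether ynol ether synthesis), and protonation should release the terminal ynol ether, to be used at once as a cold solution.

Step 5
Reactants: 7 pentacarbonyl[methoxy(1-(4-isopropoxyphenoxy)vinyl)carbene]chromium; 13 1-(ethynyloxy)-4-isopropoxybenzene
Product: 15 4-methoxy-2,5-bis(4-isopropoxyphenoxy)phenol, via tricarbonylchromium arene complex 14 (not isolated)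
Conditions: 13 (1.5 equiv, slow addition), THF (0.05 M), 50 °C, Ar; then air, EtOAc, light, rt
Reagents that add atoms: none
Why: Thermal loss of one CO from 7 opens a site for 13, which inserts into the Cr=C bond with its unsubstituted carbon bonding to the carbene carbon, and CO insertion at the new aryloxy-bearing carbene carbon then gives a chromium-bound dienylketene. Six-electron electrocyclisation of this ketene onto the vinyl CH2 terminus closes the six-membered ring B as a cyclohexadienone (overall a [3+2+1] assembly), and tautomerisation gives the 4-methoxyphenol, which stays bound to Cr(CO)3 until air releases it. The closest known reaction is the Dötz benzannulation of alkenyl(methoxy)carbene complexes of zerovalent chromium with terminal alkynes, including complexes whose alkene carries an oxygen substituent on the carbon next to the carbene carbon. No stereocentre is formed. The step needs the aryloxy group of the alkyne to end up next to the new hydroxyl, and both the small hydrogen terminus and the nucleophilic character of the unsubstituted ynol ether carbon direct that carbon to the electrophilic carbene carbon. It also needs CO insertion to outrun cyclopentannulation and a second alkyne insertion, which the alkenyl carbene on chromium, THF and a low standing concentration of alkyne all favour, while an aryloxy group stabilises the intermediate carbene far less than the amino group that stalls ynamines.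

Step 6
Reactants: 15 4-methoxy-2,5-bis(4-isopropoxyphenoxy)phenol
Product: 16 1,4-dimethoxy-2,5-bis(4-isopropoxyphenoxy)benzene
Conditions: MeI, K2CO3, acetone, reflux
Reagents that add atoms: iodomethane, CI
Why: Williamson O-methylation of the single phenol masks ring B as a hydroquinone dimethyl ether that bromine cannot oxidise to a quinone.

Step 7
Reactants: 16 1,4-dimethoxy-2,5-bis(4-isopropoxyphenoxy)benzene
Product: 17 4,4'-[(2,5-dimethoxy-1,4-phenylene)bis(oxy)]diphenol
Conditions: BCl3 (5 equiv), CH2Cl2, −78 → 0 °C; H2O
Reagents that add atoms: none
Why: Lewis-acid dealkylation with BCl3 cleaves aryl isopropyl ethers through the secondary carbocation much faster than aryl methyl ethers, so the outer phenols should be freed while the ring B methyl ethers and the diaryl ether links stay intact.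

Step 8
Reactants: 17 4,4'-[(2,5-dimethoxy-1,4-phenylene)bis(oxy)]diphenol
Product: 18 1,4-dibromo-2,5-dimethoxy-3,6-bis(2,3,5-tribromo-4-hydroxyphenoxy)benzene
Conditions: Br2 (8.5 equiv), AcOH, rt → 50 °C
Reagents that add atoms: bromine, BrBr
Why: Electrophilic aromatic bromination should first fill the four positions ortho to the free hydroxyls and the two open positions of ring B (each ortho to a methoxy and an aryloxy group), then place one bromine ortho to the ether oxygen on each outer ring, where the two open sites are equivalent and the remaining one is deactivated by the new meta bromine.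

Step 9
Reactants: 18 1,4-dibromo-2,5-dimethoxy-3,6-bis(2,3,5-tribromo-4-hydroxyphenoxy)benzene
Product: 19 3,6-dibromo-2,5-bis(2,3,5-tribromo-4-hydroxyphenoxy)benzene-1,4-diol
Conditions: BBr3 (6 equiv), CH2Cl2, −78 °C → rt; H2O
Reagents that add atoms: none
Why: BBr3 demethylation of aryl methyl ethers is reliable for di-ortho-substituted anisoles and leaves diaryl ethers and aryl bromides untouched, so the hydroquinone of ring B should be released without any redox step.

**Compound list**

1 | 4-isopropoxyphenol | CC(C)Oc1ccc(O)cc1 | starting material
2 | vinyl acetate | CC(=O)OC=C | starting material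
3 | 1-isopropoxy-4-(vinyloxy)benzene | C=COc1ccc(OC(C)C)cc1 | intermediate
4 | chromium hexacarbonyl, Cr(CO)6 | O=C=[Cr](=C=O)(=C=O)(=C=O)(=C=O)=C=O | starting material
5 | [1-(4-isopropoxyphenoxy)vinyl]lithium | [Li]C(=C)Oc1ccc(OC(C)C)cc1 | intermediate
6 | lithium pentacarbonyl[2-(4-isopropoxyphenoxy)acryloyl]chromate | [Li+].[O-]C(=[Cr](=C=O)(=C=O)(=C=O)(=C=O)=C=O)C(=C)Oc1ccc(OC(C)C)cc1 | intermediate
7 | pentacarbonyl[methoxy(1-(4-isopropoxyphenoxy)vinyl)carbene]chromium | COC(=[Cr](=C=O)(=C=O)(=C=O)(=C=O)=C=O)C(=C)Oc1ccc(OC(C)C)cc1 | intermediate
8 | trichloroethylene | ClC=C(Cl)Cl | starting material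
9 | dichloroethyne | ClC#CCl | intermediate
10 | (E)-1-[(1,2-dichlorovinyl)oxy]-4-isopropoxybenzene | Cl/C=C(/Cl)Oc1ccc(OC(C)C)cc1 | intermediate
11 | 1-[(chloroethynyl)oxy]-4-isopropoxybenzene | ClC#COc1ccc(OC(C)C)cc1 | intermediate
12 | lithium 2-(4-isopropoxyphenoxy)ethynide | [Li]C#COc1ccc(OC(C)C)cc1 | intermediate
13 | 1-(ethynyloxy)-4-isopropoxybenzene | C#COc1ccc(OC(C)C)cc1 | intermediate
14 | tricarbonyl[4-methoxy-2,5-bis(4-isopropoxyphenoxy)phenol]chromium (Cr(CO)3 bound hexahapto to ring B) | CC(C)Oc1ccc(Oc2cc(OC)c(Oc3ccc(OC(C)C)cc3)cc2O)cc1.O=C=[Cr](=C=O)=C=O | intermediate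
15 | 4-methoxy-2,5-bis(4-isopropoxyphenoxy)phenol | COc1cc(Oc2ccc(OC(C)C)cc2)c(O)cc1Oc3ccc(OC(C)C)cc3 | intermediate
16 | 1,4-dimethoxy-2,5-bis(4-isopropoxyphenoxy)benzene | COc1cc(Oc2ccc(OC(C)C)cc2)c(OC)cc1Oc3ccc(OC(C)C)cc3 | intermediate
17 | 4,4'-[(2,5-dimethoxy-1,4-phenylene)bis(oxy)]diphenol | COc1cc(Oc2ccc(O)cc2)c(OC)cc1Oc3ccc(O)cc3 | intermediate
18 | 1,4-dibromo-2,5-dimethoxy-3,6-bis(2,3,5-tribromo-4-hydroxyphenoxy)benzene | COc1c(Br)c(Oc2cc(Br)c(O)c(Br)c2Br)c(OC)c(Br)c1Oc3cc(Br)c(O)c(Br)c3Br | intermediate
19 | 3,6-dibromo-2,5-bis(2,3,5-tribromo-4-hydroxyphenoxy)benzene-1,4-diol | Oc1c(Br)cc(Oc2c(O)c(Br)c(Oc3cc(Br)c(O)c(Br)c3Br)c(O)c2Br)c(Br)c1Br | target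

**Count and risks**

Total step count: 9. Longest linear sequence: 7 steps (1 → 3 → 7 → 15 → 16 → 17 → 18 → 19; the branch through 10 and 13 is equally long).

Steps most likely to fail:

Step 5. After the first insertion the aryloxy-stabilised vinylcarbene may take up a second alkyne or cyclise without CO uptake, and the terminal ynol ether may oligomerise at 50 °C before it is consumed. In that case ring B would be bought instead of built. The fallback sets out from 1 and returns to the route at 16. Commercial 1,4-diiodo-2,5-dimethoxybenzene and 1 (2.5 equiv) under Ullmann diaryl ether conditions (CuI, N,N-dimethylglycine, Cs2CO3, dioxane, 100 °C) should pass through 1-iodo-4-(4-isopropoxyphenoxy)-2,5-dimethoxybenzene F1 and give 16 after the second C–O coupling.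

Step 2. Deprotonation may occur on the aromatic ring ortho to an ether oxygen instead of at the vinylic carbon, or the lithiated enol ether may lose aryloxide by α-elimination before Cr(CO)6 traps it. The fallback sets out from 13 and returns at 5. Hydrostannation of 13 with Bu3SnH and Pd(PPh3)4 (zerovalent palladium) in THF at 0 °C should place tin on the oxygen-bearing carbon and give tributyl[1-(4-isopropoxyphenoxy)vinyl]stannane F2. Tin–lithium exchange with n-BuLi in THF at −78 °C would then generate 5 site-specifically without strong base acting on C–H bonds, and 5 continues through 6 to 7 as in step 2.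

Step 8. Bromination may stall before the crowded position ortho to the diaryl ether oxygen of each outer ring is reached, or run on to the last open position, and HBr with excess Br2 may dealkylate and oxidise ring B or cleave the 4-aryloxyphenols. The fallback sets out from 17 and returns at 18, separating the six easy bromines from the two hard ones. NBS (6 equiv) in MeCN at 0 °C should stop cleanly at 4,4'-[(2,5-dibromo-3,6-dimethoxy-1,4-phenylene)bis(oxy)]bis(2,6-dibromophenol) F3, with no HBr build-up. The last bromine on each outer ring would then be introduced with an exactly metered 2 equiv of Br2 under FeBr3 catalysis in CH2Cl2 (0 °C → rt) to give 18.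

**Further compounds**

F1 | step 5 | 1-iodo-4-(4-isopropoxyphenoxy)-2,5-dimethoxybenzene | COc1cc(Oc2ccc(OC(C)C)cc2)c(OC)cc1I
F2 | step 2 | tributyl[1-(4-isopropoxyphenoxy)vinyl]stannane | CCCC[Sn](CCCC)(CCCC)C(=C)Oc1ccc(OC(C)C)cc1
F3 | step 8 | 4,4'-[(2,5-dibromo-3,6-dimethoxy-1,4-phenylene)bis(oxy)]bis(2,6-dibromophenol) | COc1c(Br)c(Oc2cc(Br)c(O)c(Br)c2)c(OC)c(Br)c1Oc3cc(Br)c(O)c(Br)c3
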